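**Assumptions (remarks on the chemistry)**

- Atom labels C1–C11 are those of the tricyclo[5.4.0.0(2,8)]undecane skeleton of the target: C1 α-keto cyclobutane CH, C2 quaternary cyclobutane C–CH3, C3 tiglate carbon, C4 CH2, C5 angelate carbon, C6 CMe2, C7 and C8 cyclobutane CH, C9 methyl-bearing alkene carbon, C10 alkene CH, C11 C=O. The target is read as the (1R,2R,3R,5R,7S,8R) isomer with the E ester (tiglate) on O3 and the Z ester (angelate) on O5.
- The two chiral controllers are named on the basis of their usual facial preferences (Re-face addition for the methyl-ketone enolate of (−)-Ipc2BCl, Si-face addition for the (S,S)-bisphosphoramide/SiCl4 system). If either sense is the opposite, the antipode of that controller is used and nothing else changes.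

## The problem

The target is a longipinane. Its cyclobutane C1–C2–C8–C7 is spanned across C1/C8 by the enone bridge C11(=O)–C10=C9(Me) (a bicyclo[3.1.1]heptenone) and, on the opposite face, across C2/C7 by the dioxygenated bridge C3–C4–C5–C6 (a bicyclo[4.1.1]octane). No ring is fused to the four-membered ring along one bond only, and either retro-[2+2] of the cyclobutane with both bridges in place leads to an eleven-membered ring. The most congested bonds belong to the two fully substituted carbons: C2 (quaternary, in the cyclobutane, next to the C3 carbinol) and C6 (gem-dimethyl, between the C5 carbinol and the cyclobutane CH C7). C1, C2, C7 and C8 are tied together by the cage, so only one absolute sense is free. C3 and C5 (trans-1,3) sit on a bridge that is locally almost mirror-symmetric, since its two sides differ only in the remote C11=O versus C9–Me; the core cannot be trusted to control them, and diol and core must be correlated by independent reagent control. The two secondary oxygens are both neopentylic and carry different esters, and the angelate isomerises to the tiglate under basic, nucleophilic or radical conditions, so it must come last. Whenever C7 bears oxygen while C11 is a ketone, the cyclobutane is part of a strained β-dicarbonyl or β-hydroxy ketone and is open to retro-Claisen or retro-aldol cleavage, which constrains the order of events. The feature that makes the key step possible is this: C7 is the one cyclobutane carbon with a hydrogen and a single exocyclic carbon, so it can be a former carbonyl carbon, and C1–C2 is the footprint of an E-trisubstituted alkene whose more substituted end (C2) is linked to C8 through the three-atom chain C9–C10–C11. That is the pattern delivered by an intramolecular vinylketene–alkene cycloaddition, with the C9 methyl as a former exocyclic methylene and C11=O as a former tether carbinol.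

## Retrosynthesis

**O5–acyl bond (33 ⇒ 30 + 31).** The angelate is the only group that cannot pass through amine at reflux or hydrogen-atom-transfer conditions without Z→E isomerisation, so it is cut first; the tiglate, the thermodynamic isomer, can be carried. Alcohol 30 has a single free hydroxyl, so the forward acylation with angelic acid 31 needs no selectivity, only conditions that do not isomerise.

**C6–C7 bond, with C7–H (30 ⇐ 29 ⇐ 26).** This is the bond between the gem-dimethyl carbon and the cyclobutane. A polar aldol-type closure onto a C7 ketone would leave a tertiary cyclobutanol that cannot be dehydrated (the alkene would be anti-Bredt) and sits β to C11. Cutting instead as "tertiary C6 radical + C7=N–NHTs" removes the seven-membered ring, the quaternary centre and the C7 stereocentre together, leaving the bicyclic hydrazone 26 with an open chain on C2. The forward step must generate the C6 radical from an isopropenyl group by Markovnikov hydrogen-atom transfer and add it 7-exo to the hydrazone carbon; the cyclobutane holds C3 over C7, which is what makes this closure reasonable.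

**Oxidation-state cuts (26 ⇐ 24 ⇐ 22).** The C11 ketone goes back to an (S)-carbinol (triethylsilyl ether), the conjugated C9=C10 alkene to an exocyclic C9 methylidene, and the hydrazone to the C7 ketone of 22. The order is forced: C7 is masked as the hydrazone before C11 is oxidised, and the exocyclic alkene is moved into conjugation before the radical step, because its hydrogen-atom-transfer radical would open the cyclobutane.

**C1–C7 and C2–C8 (22 ⇐ vinylketene 21 ⇐ acid 19), the key cut.** Against the photochemical retro-[2+2] modes, this cut uses the one cyclobutane carbon that can be a carbonyl and gives an acyclic precursor. Acid 19 has three stereocentres, all set on open chains, whereas 22 has the bicyclo[3.1.1]heptane, the quaternary C2 and three new stereocentres. The forward reaction must give the bridged (not the fused) regiochemistry, keep the E-alkene geometry, and choose one alkene face; the temporary C11 carbinol is placed in the tether for that purpose.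

**C10–C11 (19 ⇐ 17 ⇐ 16 ⇐ enal 11 + silyl dienol ether 14, from ester 12).** A vinylogous aldol makes the whole 3-methyl-2-enoic acid terminus in one bond and sets C11 under catalyst control, independently of C3 and C5.

**C5–H and O3–acyl (11 ⇐ 10 ⇐ 9 ⇐ 7 + aldehyde 8).** An Evans–Tishchenko reduction of the β-hydroxy ketone 7 with tiglaldehyde 8 sets C5 anti to C3, puts the tiglate on O3 and leaves O5 free; this solves the differentiation of the two neopentylic oxygens while they are still on an open chain.

**C3–C4 and C1=C2 (7 ⇐ 3 + 4; 3 ⇐ 1 + 2).** A methyl-ketone aldol joins enone 4 to the E enal 3, which comes from a Wittig reaction of the commercial aldehyde 1 and ylide 2. Two aldols around the central C5 unit 3 thus build the whole C15 chain.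

## Roads not taken

Alternative 1: Retro-[2+2] of the cyclobutane with both bridges in place (C1–C7 and C2–C8), the most obvious cut of a cyclobutane. The precursor is the eleven-membered (2E,8E,10Z)-trienone A1 and the forward step a transannular enone–alkene photocycloaddition. A1 is harder to make than the target: a medium ring with two E alkenes and a cross-conjugated dienone, closed by a macrocyclisation. Nothing in A1 fixes the faces of either alkene, so the four cyclobutane centres would depend on ring conformation; first bonding through a five-membered ring (C1–C8) would give the fused isomer; and E/Z photoisomerisation of the ring alkenes and of the angelate competes. The chosen plan closes the four-membered ring thermally from an open chain with a defined control element.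

Alternative 2: Cut only C1–C7, by analogy with the biogenesis. The precursor is the cis-fused bicyclo[5.4.0]undecenedione A2; Norrish–Yang cyclisation (γ-hydrogen abstraction at C1 by the excited C7 ketone) would give cyclobutanol A3, followed by deoxygenation. A2 already carries four stereocentres on a fused six/seven system and is no simpler to make than the chain used here. α-Cleavage at the quaternary C6–C7 bond, fragmentation of the 1,4-biradical and the competing enone chromophore all threaten the key step. A3 is a cyclobutanol β to the C11 ketone (retro-aldol), and a hindered tertiary deoxygenation would still be needed. The chosen plan never places oxygen on C7 once C11 is a ketone.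

Alternative 3: Cut C2–C3 and C6–C7, i.e. take the four-carbon bridge off the cyclobutane. The precursor is the bicyclobutane enone A4, whose central C2–C7 bond would be opened by a strain-release annulation with a dioxygenated four-carbon partner. A4 has no short or enantioselective access compatible with the enone. A two-bond addition across the central bond that puts carbon on the methyl-bearing bridgehead has no close precedent. The C3/C5 stereocentres would have to be matched to the chirality of A4 in the same step without any control element. The chosen plan sets C3, C5 and the temporary C11 centre by three independent, well-understood reactions.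

Key step: step 10

## Steps

Step 1
Reactants: 1 2,2-dimethoxyacetaldehyde; 2 2-(triphenyl-λ5-phosphanylidene)propanal
Product: 3 (2E)-4,4-dimethoxy-2-methylbut-2-enal
Conditions: toluene, 80 °C
Reagents that add atoms: none
Why: Wittig olefination with a stabilised α-methyl formyl ylide; the E alkene is expected, which later places the C2 methyl cis to C11 and the oxygenated chain anti to the enone bridge, and the acetal keeps C11 masked while C3 reacts.

Step 2
Reactants: 4 3-methylbut-3-en-2-one; 3 (2E)-4,4-dimethoxy-2-methylbut-2-enal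
Product: 7 (5R,6E)-5-hydroxy-8,8-dimethoxy-2,6-dimethylocta-1,6-dien-3-one, via boron enolate 5 (not isolated), via boron aldolate 6 (not isolated)
Conditions: (−)-Ipc2BCl, Et3N, Et2O, 0 °C; then 3, −78 to −20 °C; then H2O2, MeOH, pH 7 buffer
Reagents that add atoms: none
Why: Boron-mediated aldol addition of a methyl ketone (diisopinocampheylboron enolate): 4 can enolise only at its methyl group, and reagent-controlled addition to the Re face of the non-enolisable enal sets C3 (5R in 7); any minor enantiomer becomes a separable diastereomer once the independently controlled C11 centre is installed in step 7.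

Step 3
Reactants: 7 (5R,6E)-5-hydroxy-8,8-dimethoxy-2,6-dimethylocta-1,6-dien-3-one; 8 (2E)-2-methylbut-2-enal
Product: 9 (3R,5R,6E)-3-hydroxy-8,8-dimethoxy-2,6-dimethylocta-1,6-dien-5-yl (2E)-2-methylbut-2-enoate
Conditions: SmI2 (0.3 equiv, premixed with excess 8), THF, −10 °C
Reagents that add atoms: none
Why: Evans–Tishchenko reduction: the C3 hydroxyl forms a hemiacetal with 8 on trivalent samarium and delivers its hydride intramolecularly to the C5 carbonyl through a chair-like chelate, giving the 1,3-anti (3R,5R) relationship; the aldehyde ends as the tiglate on O3 and O5 is left free, so one operation sets C5, installs the first ester and differentiates the two oxygens.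

Step 4
Reactants: 9 (3R,5R,6E)-3-hydroxy-8,8-dimethoxy-2,6-dimethylocta-1,6-dien-5-yl (2E)-2-methylbut-2-enoate
Product: 10 (3R,5R,6E)-3-[(tert-butyldimethylsilyl)oxy]-8,8-dimethoxy-2,6-dimethylocta-1,6-dien-5-yl (2E)-2-methylbut-2-enoate
Conditions: TBSCl, imidazole, DMF, rt
Reagents that add atoms: tert-butyldimethylsilyl chloride, CC(C)(C)[Si](C)(C)Cl
Why: Silylation of the only free (allylic, unhindered) hydroxyl; the TBS ether is chosen to outlast the triethylsilyl ether used at C11 and to keep O5 free of acyl groups until the angelate is attached last.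

Step 5
Reactants: 10 (3R,5R,6E)-3-[(tert-butyldimethylsilyl)oxy]-8,8-dimethoxy-2,6-dimethylocta-1,6-dien-5-yl (2E)-2-methylbut-2-enoate
Product: 11 (2E,4R,6R)-6-[(tert-butyldimethylsilyl)oxy]-3,7-dimethyl-1-oxoocta-2,7-dien-4-yl (2E)-2-methylbut-2-enoate
Conditions: oxalic acid (aq.), THF, rt
Reagents that add atoms: water, O
Why: Mild acid hydrolysis of an α,β-unsaturated dimethyl acetal, which is much faster than cleavage of the secondary TBS ether or the ester; it unveils the C11 aldehyde as the E enal.

Step 6
Reactants: 12 methyl 3-methylbut-2-enoate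
Product: 14 tert-butyl[(1-methoxy-3-methylbuta-1,3-dien-1-yl)oxy]dimethylsilane, via lithium dienolate 13 (not isolated)
Conditions: LiN(iPr)2, THF, −78 °C; then TBSCl, DMPU
Reagents that add atoms: tert-butyldimethylsilyl chloride, CC(C)(C)[Si](C)(C)Cl
Why: γ-Deprotonation of the senecioate ester and O-silylation of the dienolate give the silyl dienol ether for the vinylogous aldol; the geometry of its C1=C2 bond is of no consequence.

Step 7
Reactants: 11 (2E,4R,6R)-6-[(tert-butyldimethylsilyl)oxy]-3,7-dimethyl-1-oxoocta-2,7-dien-4-yl (2E)-2-methylbut-2-enoate; 14 tert-butyl[(1-methoxy-3-methylbuta-1,3-dien-1-yl)oxy]dimethylsilane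
Product: 16 methyl (2E,5S,6E,8R,10R)-10-[(tert-butyldimethylsilyl)oxy]-5-hydroxy-3,7,11-trimethyl-8-{[(2E)-2-methylbut-2-enoyl]oxy}dodeca-2,6,11-trienoate, via trichlorosilyl ether 15 (not isolated)
Conditions: SiCl4, (S,S)-bisphosphoramide (pentane-1,5-diyl-linked bis(N,N'-dimethyl-1,1'-binaphthyl-2,2'-diamine phosphoramide), cat.), iPr2NEt (cat.), CH2Cl2, −78 °C; aq. NaHCO3 work-up
Reagents that add atoms: none
Why: Catalytic enantioselective vinylogous Mukaiyama aldol (chiral Lewis-base-bound SiCl3 cation): γ-selective addition to the Si face of the enal sets C11 (5S) under catalyst control and gives the E enoate that is the vinylketene precursor; the C11 carbinol is a temporary stereocentre that steers step 10 and later becomes the ketone.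

Step 8
Reactants: 16 methyl (2E,5S,6E,8R,10R)-10-[(tert-butyldimethylsilyl)oxy]-5-hydroxy-3,7,11-trimethyl-8-{[(2E)-2-methylbut-2-enoyl]oxy}dodeca-2,6,11-trienoate
Product: 17 methyl (2E,5S,6E,8R,10R)-10-[(tert-butyldimethylsilyl)oxy]-3,7,11-trimethyl-8-{[(2E)-2-methylbut-2-enoyl]oxy}-5-[(triethylsilyl)oxy]dodeca-2,6,11-trienoate
Conditions: TESCl, imidazole, CH2Cl2, 0 °C
Reagents that add atoms: chlorotriethylsilane, CC[Si](CC)(CC)Cl
Why: Silylation; the triethylsilyl ether is bulky enough to act as the facial control element in step 10 and labile enough to be removed later in the presence of the TBS ether.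

Step 9
Reactants: 17 methyl (2E,5S,6E,8R,10R)-10-[(tert-butyldimethylsilyl)oxy]-3,7,11-trimethyl-8-{[(2E)-2-methylbut-2-enoyl]oxy}-5-[(triethylsilyl)oxy]dodeca-2,6,11-trienoate
Product: 19 (2E,5S,6E,8R,10R)-10-[(tert-butyldimethylsilyl)oxy]-3,7,11-trimethyl-8-{[(2E)-2-methylbut-2-enoyl]oxy}-5-[(triethylsilyl)oxy]dodeca-2,6,11-trienoic acid, via trimethylstannyl ester 18 (not isolated)
Conditions: Me3SnOH, 1,2-dichloroethane, 80 °C; dilute aq. HCl work-up
Reagents that add atoms: trimethyltin hydroxide, C[Sn](C)(C)O
Why: Mild, non-basic hydrolysis of a methyl ester with Me3SnOH, which should be selective for the unhindered methyl ester over the secondary tiglate and leaves both silyl ethers and the δ-silyloxy enoate untouched (no enolisation, no elimination).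

Step 10
Reactants: 19 (2E,5S,6E,8R,10R)-10-[(tert-butyldimethylsilyl)oxy]-3,7,11-trimethyl-8-{[(2E)-2-methylbut-2-enoyl]oxy}-5-[(triethylsilyl)oxy]dodeca-2,6,11-trienoic acid
Product: 22 (1R,3R)-3-[(tert-butyldimethylsilyl)oxy]-4-methyl-1-[(1R,4S,5R,7R)-7-methyl-2-methylidene-6-oxo-4-[(triethylsilyl)oxy]bicyclo[3.1.1]heptan-7-yl]pent-4-en-1-yl (2E)-2-methylbut-2-enoate, via acid chloride 20 (not isolated), via vinylketene 21 (not isolated)
Conditions: 1-chloro-N,N,2-trimethylprop-1-en-1-amine, CH2Cl2, 0 °C to rt; then slow addition to Et3N, toluene, 110 °C (high dilution)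
Reagents that add atoms: none
Why: Et3N removes HCl from 20 across C7–C8–C9–CH3 (γ-deprotonation at the methyl group) to give vinylketene 21, which adds thermally to the C1=C2 alkene in a concerted but asynchronous [2+2] process; the closest known reaction is the intramolecular vinylketene–alkene cycloaddition of geranic- and farnesic-type acid chlorides to 2-methylidenebicyclo[3.1.1]heptan-6-ones. The electrophilic ketene carbon C7 bonds to the less substituted alkene carbon C1 (six-membered ring C7–C8–C9–C10–C11–C1, 6-exo) while positive charge builds on the trisubstituted carbon C2, which then bonds to the ketene α-carbon C8 and closes the cyclobutanone in the bridged (bicyclo[3.1.1]) rather than the fused sense. C2: the addition is suprafacial on the E alkene, so the methyl group stays cis to C11 (syn to the three-carbon bridge) and the oxygenated chain points over C7, as the later ring closure requires. C1 and C8: the alkene face is chosen by the C11 stereocentre, because allylic 1,3-strain with the Z-methyl on C2 holds the C11–H bond in the alkene plane, the tether carbon C10 must lie on the attacked face, and the OSiEt3 group is therefore on the far face and ends cis to the carbonyl bridge; C8 follows from the bridge. The C3 stereocentre has only hydrogen as its 1,3-allylic partner on C1 and should exert little bias, so the (S)-carbinol at C11 should translate into the (1R,2R,8R) core. Only the C1=C2 alkene is within reach of the ketene (the isopropenyl group is too remote), and high dilution suppresses ketene dimerisation. A minor cycloadduct from the opposite face would be a diastereomer, since C3 and C5 are fixed, and separable.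

Step 11
Reactants: 22 (1R,3R)-3-[(tert-butyldimethylsilyl)oxy]-4-methyl-1-[(1R,4S,5R,7R)-7-methyl-2-methylidene-6-oxo-4-[(triethylsilyl)oxy]bicyclo[3.1.1]heptan-7-yl]pent-4-en-1-yl (2E)-2-methylbut-2-enoate
Product: 24 N'-tosylhydrazone of the ring ketone of 22 with the triethylsilyl ether cleaved to the free (4S)-alcohol, via triethylsilyl-protected tosylhydrazone 23 (not isolated)
Conditions: TsNHNH2, THF/MeOH, rt; then PPTS, rt
Reagents that add atoms: 4-methylbenzenesulfonohydrazide, Cc1ccc(cc1)S(=O)(=O)NN
Why: Condensation of the strained, electrophilic cyclobutanone (the only ketone present) with the sulfonylhydrazide, then acid-catalysed methanolysis of the triethylsilyl ether, which the secondary TBS ether should survive; masking C7 before C11 is oxidised avoids a non-enolisable 2-acylcyclobutanone that would be open to retro-Claisen ring opening.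

Step 12
Reactants: 24 N'-tosylhydrazone of the ring ketone of 22 with the triethylsilyl ether cleaved to the free (4S)-alcohol
Product: 26 N'-tosylhydrazone (at C6) of the 4,7-dimethylbicyclo[3.1.1]hept-3-ene-2,6-dione that carries at C7 the (1R,3R)-3-[(tert-butyldimethylsilyl)oxy]-4-methyl-1-{[(2E)-2-methylbut-2-enoyl]oxy}pent-4-en-1-yl chain, via exocyclic β,γ-unsaturated ketone 25 (not isolated)
Conditions: nPr4N[RuO4] (cat.), N-methylmorpholine N-oxide, 4 Å molecular sieves, CH2Cl2, rt; then DBU (cat.), rt
Reagents that add atoms: none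
Why: Ley–Griffith oxidation of the secondary C11 alcohol, then base-catalysed migration of the exocyclic alkene into conjugation (only C10 can be deprotonated, C1 being a bridgehead); this gives the verbenone-type enone and removes the exocyclic alkene, whose radical in step 13 would be a ring-opening cyclobutylcarbinyl radical.

Step 13
Reactants: 26 N'-tosylhydrazone (at C6) of the 4,7-dimethylbicyclo[3.1.1]hept-3-ene-2,6-dione that carries at C7 the (1R,3R)-3-[(tert-butyldimethylsilyl)oxy]-4-methyl-1-{[(2E)-2-methylbut-2-enoyl]oxy}pent-4-en-1-yl chain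
Product: 29 (1R,2R,3R,5R,7S,8R)-5-[(tert-butyldimethylsilyl)oxy]-2,6,6,9-tetramethyl-11-oxotricyclo[5.4.0.0(2,8)]undec-9-en-3-yl (2E)-2-methylbut-2-enoate, via N-alkyl-N'-tosylhydrazine 27 (not isolated), via monoalkyldiazene 28 (not isolated)
Conditions: Fe(acac)3 (cat.), PhSiH3, EtOH, 60 °C
Reagents that add atoms: none
Why: Hydrogen-atom-transfer-initiated radical reductive alkylation of a ketone sulfonylhydrazone: Markovnikov H-atom transfer to the isopropenyl group gives the tertiary C6 radical, which the cyclobutane holds over the upper face of C7 and which adds 7-exo to the C=N carbon; loss of sulfinate and N2 leaves C7–H. The configuration at C7 is dictated by the new bridge (C6 can only be anti to the enone bridge), so the step forms the seven-membered ring, the C6 quaternary centre and C7 without leaving oxygen on the cyclobutane.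

Step 14
Reactants: 29 (1R,2R,3R,5R,7S,8R)-5-[(tert-butyldimethylsilyl)oxy]-2,6,6,9-tetramethyl-11-oxotricyclo[5.4.0.0(2,8)]undec-9-en-3-yl (2E)-2-methylbut-2-enoate
Product: 30 (1R,2R,3R,5R,7S,8R)-5-hydroxy-2,6,6,9-tetramethyl-11-oxotricyclo[5.4.0.0(2,8)]undec-9-en-3-yl (2E)-2-methylbut-2-enoate
Conditions: HF (48% aq.), MeCN, rt
Reagents that add atoms: none
Why: Acidic desilylation of the now neopentylic TBS ether; the enone, the tiglate and the cage should tolerate aqueous HF, and non-basic conditions avoid acyl migration.

Step 15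
Reactants: 30 (1R,2R,3R,5R,7S,8R)-5-hydroxy-2,6,6,9-tetramethyl-11-oxotricyclo[5.4.0.0(2,8)]undec-9-en-3-yl (2E)-2-methylbut-2-enoate; 31 (2Z)-2-methylbut-2-enoic acid
Product: 33 (1R,2R,3R,5R,7S,8R)-2,6,6,9-tetramethyl-5-{[(2Z)-2-methylbut-2-enoyl]oxy}-11-oxotricyclo[5.4.0.0(2,8)]undec-9-en-3-yl (2E)-2-methylbut-2-enoate, via mixed anhydride 32 (not isolated)
Conditions: 31, 2,4,6-trichlorobenzoyl chloride, Et3N, toluene, rt; then 30, 80 °C
Reagents that add atoms: none
Why: Acylation through the mixed 2,4,6-trichlorobenzoic anhydride without a nucleophilic catalyst (Yamaguchi-type acyl transfer on heating), conditions chosen because they should not isomerise the Z-configured angelate; only one hydroxyl is free, so no selectivity issue arises.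

## Compound list

1 | 2,2-dimethoxyacetaldehyde | COC(OC)C=O | starting material
2 | 2-(triphenyl-λ5-phosphanylidene)propanal | CC(C=O)=P(c1ccccc1)(c1ccccc1)c1ccccc1 | starting material
3 | (2E)-4,4-dimethoxy-2-methylbut-2-enal | O=C/C(C)=C/C(OC)OC | intermediate
4 | 3-methylbut-3-en-2-one | CC(=O)C(C)=C | starting material
5 | 2-{[bis((−)-isopinocampheyl)boranyl]oxy}-3-methylbuta-1,3-diene (isopinocampheyl groups derived from (+)-α-pinene) | C=C(C)C(=C)OB([C@@H]1C[C@@H]2C[C@H]([C@H]1C)C2(C)C)[C@@H]1C[C@@H]2C[C@H]([C@H]1C)C2(C)C | intermediate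
6 | (5R)-O-[bis((−)-isopinocampheyl)boranyl] derivative of 7 | C=C(C)C(=O)C[C@@H](OB([C@@H]1C[C@@H]2C[C@H]([C@H]1C)C2(C)C)[C@@H]1C[C@@H]2C[C@H]([C@H]1C)C2(C)C)/C(C)=C/C(OC)OC | intermediate
7 | (5R,6E)-5-hydroxy-8,8-dimethoxy-2,6-dimethylocta-1,6-dien-3-one | C=C(C)C(=O)C[C@@H](O)/C(C)=C/C(OC)OC | intermediate
8 | (2E)-2-methylbut-2-enal | C/C=C(\C)C=O | starting material
9 | (3R,5R,6E)-3-hydroxy-8,8-dimethoxy-2,6-dimethylocta-1,6-dien-5-yl (2E)-2-methylbut-2-enoate | C=C(C)[C@H](O)C[C@@H](OC(=O)/C(C)=C/C)/C(C)=C/C(OC)OC | intermediate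
10 | (3R,5R,6E)-3-[(tert-butyldimethylsilyl)oxy]-8,8-dimethoxy-2,6-dimethylocta-1,6-dien-5-yl (2E)-2-methylbut-2-enoate | C=C(C)[C@H](O[Si](C)(C)C(C)(C)C)C[C@@H](OC(=O)/C(C)=C/C)/C(C)=C/C(OC)OC | intermediate
11 | (2E,4R,6R)-6-[(tert-butyldimethylsilyl)oxy]-3,7-dimethyl-1-oxoocta-2,7-dien-4-yl (2E)-2-methylbut-2-enoate | C=C(C)[C@H](O[Si](C)(C)C(C)(C)C)C[C@@H](OC(=O)/C(C)=C/C)/C(C)=C/C=O | intermediate
12 | methyl 3-methylbut-2-enoate | COC(=O)C=C(C)C | starting material
13 | lithium 1-methoxy-3-methylbuta-1,3-dien-1-olate (one C1=C2 isomer drawn) | C=C(C)/C=C(\OC)[O-].[Li+] | intermediate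
14 | tert-butyl[(1-methoxy-3-methylbuta-1,3-dien-1-yl)oxy]dimethylsilane (one C1=C2 isomer drawn) | C=C(C)/C=C(\OC)O[Si](C)(C)C(C)(C)C | intermediate
15 | 5-O-trichlorosilyl ether of 16 | COC(=O)/C=C(\C)C[C@H](O[Si](Cl)(Cl)Cl)/C=C(\C)[C@H](OC(=O)/C(C)=C/C)C[C@@H](O[Si](C)(C)C(C)(C)C)C(C)=C | intermediate
16 | methyl (2E,5S,6E,8R,10R)-10-[(tert-butyldimethylsilyl)oxy]-5-hydroxy-3,7,11-trimethyl-8-{[(2E)-2-methylbut-2-enoyl]oxy}dodeca-2,6,11-trienoate | COC(=O)/C=C(\C)C[C@H](O)/C=C(\C)[C@H](OC(=O)/C(C)=C/C)C[C@@H](O[Si](C)(C)C(C)(C)C)C(C)=C | intermediate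
17 | methyl (2E,5S,6E,8R,10R)-10-[(tert-butyldimethylsilyl)oxy]-3,7,11-trimethyl-8-{[(2E)-2-methylbut-2-enoyl]oxy}-5-[(triethylsilyl)oxy]dodeca-2,6,11-trienoate | COC(=O)/C=C(\C)C[C@H](O[Si](CC)(CC)CC)/C=C(\C)[C@H](OC(=O)/C(C)=C/C)C[C@@H](O[Si](C)(C)C(C)(C)C)C(C)=C | intermediate
18 | trimethylstannyl ester of acid 19 | C[Sn](C)(C)OC(=O)/C=C(\C)C[C@H](O[Si](CC)(CC)CC)/C=C(\C)[C@H](OC(=O)/C(C)=C/C)C[C@@H](O[Si](C)(C)C(C)(C)C)C(C)=C | intermediate
19 | (2E,5S,6E,8R,10R)-10-[(tert-butyldimethylsilyl)oxy]-3,7,11-trimethyl-8-{[(2E)-2-methylbut-2-enoyl]oxy}-5-[(triethylsilyl)oxy]dodeca-2,6,11-trienoic acid | OC(=O)/C=C(\C)C[C@H](O[Si](CC)(CC)CC)/C=C(\C)[C@H](OC(=O)/C(C)=C/C)C[C@@H](O[Si](C)(C)C(C)(C)C)C(C)=C | intermediate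
20 | acid chloride of 19 | ClC(=O)/C=C(\C)C[C@H](O[Si](CC)(CC)CC)/C=C(\C)[C@H](OC(=O)/C(C)=C/C)C[C@@H](O[Si](C)(C)C(C)(C)C)C(C)=C | intermediate
21 | (5S,6E,8R,10R)-10-[(tert-butyldimethylsilyl)oxy]-7,11-dimethyl-3-methylidene-1-oxo-5-[(triethylsilyl)oxy]dodeca-1,6,11-trien-8-yl (2E)-2-methylbut-2-enoate (vinylketene) | O=C=CC(=C)C[C@H](O[Si](CC)(CC)CC)/C=C(\C)[C@H](OC(=O)/C(C)=C/C)C[C@@H](O[Si](C)(C)C(C)(C)C)C(C)=C | intermediate
22 | (1R,3R)-3-[(tert-butyldimethylsilyl)oxy]-4-methyl-1-[(1R,4S,5R,7R)-7-methyl-2-methylidene-6-oxo-4-[(triethylsilyl)oxy]bicyclo[3.1.1]heptan-7-yl]pent-4-en-1-yl (2E)-2-methylbut-2-enoate (chain anti to the three-carbon bridge, silyl ether cis to the carbonyl bridge) | O=C1[C@@H]2C(=C)C[C@H](O[Si](CC)(CC)CC)[C@H]1[C@]2(C)[C@H](OC(=O)/C(C)=C/C)C[C@@H](O[Si](C)(C)C(C)(C)C)C(C)=C | intermediate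
23 | N'-tosylhydrazone of the ring ketone of 22 (either C=N isomer) | Cc1ccc(cc1)S(=O)(=O)NN=C1[C@@H]2C(=C)C[C@H](O[Si](CC)(CC)CC)[C@H]1[C@]2(C)[C@H](OC(=O)/C(C)=C/C)C[C@@H](O[Si](C)(C)C(C)(C)C)C(C)=C | intermediate
24 | N'-tosylhydrazone of the ring ketone of 22 with the triethylsilyl ether cleaved to the free (4S)-alcohol | Cc1ccc(cc1)S(=O)(=O)NN=C1[C@@H]2C(=C)C[C@H](O)[C@H]1[C@]2(C)[C@H](OC(=O)/C(C)=C/C)C[C@@H](O[Si](C)(C)C(C)(C)C)C(C)=C | intermediate
25 | 4-oxo-2-methylidene analogue of 24 (exocyclic β,γ-unsaturated ketone) | Cc1ccc(cc1)S(=O)(=O)NN=C1[C@@H]2C(=C)CC(=O)[C@H]1[C@]2(C)[C@H](OC(=O)/C(C)=C/C)C[C@@H](O[Si](C)(C)C(C)(C)C)C(C)=C | intermediate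
26 | N'-tosylhydrazone (at C6) of the 4,7-dimethylbicyclo[3.1.1]hept-3-ene-2,6-dione carrying at C7 the (1R,3R)-3-[(tert-butyldimethylsilyl)oxy]-4-methyl-1-{[(2E)-2-methylbut-2-enoyl]oxy}pent-4-en-1-yl chain | Cc1ccc(cc1)S(=O)(=O)NN=C1[C@@H]2C(C)=CC(=O)[C@H]1[C@]2(C)[C@H](OC(=O)/C(C)=C/C)C[C@@H](O[Si](C)(C)C(C)(C)C)C(C)=C | intermediate
27 | 7-(N'-tosylhydrazinyl) derivative of 29 | CC(C)(C)[Si](C)(C)O[C@@H]1C[C@@H](OC(=O)/C(C)=C/C)[C@@]2(C)[C@@H]3C(=O)C=C(C)[C@H]2[C@]3(NNS(=O)(=O)c2ccc(C)cc2)C1(C)C | intermediate
28 | 7-diazenyl derivative of 29 | CC(C)(C)[Si](C)(C)O[C@@H]1C[C@@H](OC(=O)/C(C)=C/C)[C@@]2(C)[C@@H]3C(=O)C=C(C)[C@H]2[C@]3(N=N)C1(C)C | intermediate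
29 | (1R,2R,3R,5R,7S,8R)-5-[(tert-butyldimethylsilyl)oxy]-2,6,6,9-tetramethyl-11-oxotricyclo[5.4.0.0(2,8)]undec-9-en-3-yl (2E)-2-methylbut-2-enoate | CC(C)(C)[Si](C)(C)O[C@@H]1C[C@@H](OC(=O)/C(C)=C/C)[C@@]2(C)[C@@H]3C(=O)C=C(C)[C@H]2[C@@H]3C1(C)C | intermediate
30 | (1R,2R,3R,5R,7S,8R)-5-hydroxy-2,6,6,9-tetramethyl-11-oxotricyclo[5.4.0.0(2,8)]undec-9-en-3-yl (2E)-2-methylbut-2-enoate | O[C@@H]1C[C@@H](OC(=O)/C(C)=C/C)[C@@]2(C)[C@@H]3C(=O)C=C(C)[C@H]2[C@@H]3C1(C)C | intermediate
31 | (2Z)-2-methylbut-2-enoic acid (angelic acid) | C/C=C(/C)C(=O)O | starting material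
32 | (2Z)-2-methylbut-2-enoic 2,4,6-trichlorobenzoic anhydride | C/C=C(/C)C(=O)OC(=O)c1c(Cl)cc(Cl)cc1Cl | intermediate
33 | (1R,2R,3R,5R,7S,8R)-2,6,6,9-tetramethyl-5-{[(2Z)-2-methylbut-2-enoyl]oxy}-11-oxotricyclo[5.4.0.0(2,8)]undec-9-en-3-yl (2E)-2-methylbut-2-enoate | C/C=C(/C)C(=O)O[C@@H]1C[C@@H](OC(=O)/C(C)=C/C)[C@@]2(C)[C@@H]3C(=O)C=C(C)[C@H]2[C@@H]3C1(C)C | target

## Step count and least certain steps

Total: 15 steps. Longest linear sequence: 14 steps (steps 1–5 and 7–15); step 6 is a one-step side branch.

**Step 10 (key step).** The most likely failure is a cycloaddition too slow to compete with ketene dimerisation and oligomerisation: the C1=C2 alkene is flanked by two allylic C–O bonds, which lower its nucleophilicity, and the new quaternary centre C2 carries a branched chain. Two lesser risks are γ-deprotonation at C10 instead of the methyl group and leakage to the other alkene face. The C10-derived dienylketene would, if it cyclises, give the endocyclic alkene isomer, which converges on 26 after steps 11 and 12. The fallback sets out from 19 and returns at 22 and replaces the ketene by a cationic heterocumulene. The acid 19 would be converted (same chloroenamine, then Me2NH) into the N,N-dimethylamide F1. Tf2O and 2,4,6-collidine in CH2Cl2 would give, by O-triflation and loss of a γ-proton, the vinylketeniminium triflate F2, a far stronger electrophile than 21, which should add to C1=C2 in the same orientation. The resulting cyclobutaniminium triflate F3 would be hydrolysed with aqueous NaHCO3 to 22.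

**Step 13.** The most likely failure is reduction of the tertiary C6 radical before it adds to the hydrazone, because a 7-exo closure is slower than the five- and six-membered closures for which this reaction type is established. Hydrogen-atom transfer to the tiglate or the enone, or fragmentation of the cyclobutane at the hydrazinyl-radical stage, are further possibilities. The fallback sets out from 26 and returns at 29 and separates radical generation from the hydride source. Markovnikov hydrochlorination of the isopropenyl group (HCl, CH2Cl2, −78 °C) would give the tertiary chloride F4. Bu3SnH and AIBN, added by syringe pump in benzene at reflux, would regenerate the same C6 radical in a classical chain process at very low hydride concentration, so that the 7-exo addition can compete; loss of sulfinyl radical and N2 then gives 29.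

**Step 3.** The most likely failure is a sluggish hydride transfer, because the hydride donor is the hemiacetal of a conjugated aldehyde and the acceptor is a conjugated ketone; retro-aldol cleavage or 1,3-acyl migration could then intervene. The fallback sets out from 7 and returns at 9 and replaces internal hydride delivery by reagent control. Acylation of 7 (tigloyl chloride, pyridine, CH2Cl2, 0 °C) would give the β-acyloxy enone (5R,6E)-8,8-dimethoxy-2,6-dimethyl-3-oxoocta-1,6-dien-5-yl (2E)-2-methylbut-2-enoate F5. Corey–Bakshi–Shibata reduction of its alkenyl ketone with the (S)-B-methyl oxazaborolidine and catecholborane (alkenyl as the large group) should give the (3R)-allylic alcohol 9.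

**Step 12.** The most likely failure is attack of the oxidant on the N–H sulfonylhydrazone (oxidative cleavage back to the ketone or over-oxidation at nitrogen). The fallback sets out from 22 and returns at 26 and masks C7 differently during the oxidation. Treatment of 22 with HC(OMe)3 and PPTS in MeOH would ketalise the cyclobutanone and cleave the triethylsilyl ether to give the dimethyl ketal alcohol F6. The same oxidation and isomerisation would give the dimethyl ketal enone F7, in which C7 is sp3 and no β-dicarbonyl exists. Acid-catalysed exchange of the ketal with TsNHNH2 would then give 26.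

**Step 15.** The most likely failure is slow acylation of the neopentylic C5 hydroxyl, so that forcing conditions isomerise the angelate to the tiglate. The fallback sets out from 30 and returns at 33 and builds the Z alkene on the molecule instead of transferring it. Esterification of 30 with 2-[bis(2,2,2-trifluoroethoxy)phosphoryl]propanoic acid (carbodiimide, DMAP) would give the phosphonopropionate F8. Still–Gennari olefination (KN(SiMe3)2, 18-crown-6, THF, −78 °C, then acetaldehyde) should then give the (Z)-2-methylbut-2-enoate 33.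

## Further compounds

F1 | step 10 | N,N-dimethylamide of acid 19 | CN(C)C(=O)/C=C(\C)C[C@H](O[Si](CC)(CC)CC)/C=C(\C)[C@H](OC(=O)/C(C)=C/C)C[C@@H](O[Si](C)(C)C(C)(C)C)C(C)=C
F2 | step 10 | N,N-dimethyl vinylketeniminium triflate derived from F1 | C[N+](C)=C=CC(=C)C[C@H](O[Si](CC)(CC)CC)/C=C(\C)[C@H](OC(=O)/C(C)=C/C)C[C@@H](O[Si](C)(C)C(C)(C)C)C(C)=C.[O-]S(=O)(=O)C(F)(F)F
F3 | step 10 | N,N-dimethyliminium triflate of ketone 22 (cyclobutaniminium salt) | C[N+](C)=C1[C@@H]2C(=C)C[C@H](O[Si](CC)(CC)CC)[C@H]1[C@]2(C)[C@H](OC(=O)/C(C)=C/C)C[C@@H](O[Si](C)(C)C(C)(C)C)C(C)=C.[O-]S(=O)(=O)C(F)(F)F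
F4 | step 13 | tertiary chloride from Markovnikov addition of HCl to the isopropenyl group of 26 | Cc1ccc(cc1)S(=O)(=O)NN=C1[C@@H]2C(C)=CC(=O)[C@H]1[C@]2(C)[C@H](OC(=O)/C(C)=C/C)C[C@@H](O[Si](C)(C)C(C)(C)C)C(C)(C)Cl
F5 | step 3 | (5R,6E)-8,8-dimethoxy-2,6-dimethyl-3-oxoocta-1,6-dien-5-yl (2E)-2-methylbut-2-enoate | C=C(C)C(=O)C[C@@H](OC(=O)/C(C)=C/C)/C(C)=C/C(OC)OC
F6 | step 12 | 6,6-dimethyl ketal of 22 with the triethylsilyl ether cleaved to the free (4S)-alcohol | COC1(OC)[C@@H]2C(=C)C[C@H](O)[C@H]1[C@]2(C)[C@H](OC(=O)/C(C)=C/C)C[C@@H](O[Si](C)(C)C(C)(C)C)C(C)=C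
F7 | step 12 | 6,6-dimethoxy-4,7-dimethylbicyclo[3.1.1]hept-3-en-2-one carrying the side chain of 26 at C7 | COC1(OC)[C@@H]2C(C)=CC(=O)[C@H]1[C@]2(C)[C@H](OC(=O)/C(C)=C/C)C[C@@H](O[Si](C)(C)C(C)(C)C)C(C)=C
F8 | step 15 | 5-O-{2-[bis(2,2,2-trifluoroethoxy)phosphoryl]propanoyl} derivative of 30 (epimers at the phosphonate carbon) | CC(P(=O)(OCC(F)(F)F)OCC(F)(F)F)C(=O)O[C@@H]1C[C@@H](OC(=O)/C(C)=C/C)[C@@]2(C)[C@@H]3C(=O)C=C(C)[C@H]2[C@@H]3C1(C)C
A1 | alternative 1 | (2E,8E,10Z)-3,7,7,10-tetramethylcycloundeca-2,8,10-trien-1-one carrying the tiglate at C4 and the angelate at C6 | C/C=C(/C)C(=O)O[C@@H]1C[C@@H](OC(=O)/C(C)=C/C)/C(C)=C/C(=O)/C=C(C)\C=C\C1(C)C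
A2 | alternative 2 | cis-fused bicyclo[5.4.0]undecenedione (the target with the C1–C7 bond cut, C7 as ketone, C1 as CH2) | C/C=C(/C)C(=O)O[C@@H]1C[C@@H](OC(=O)/C(C)=C/C)[C@@]2(C)CC(=O)C=C(C)[C@H]2C(=O)C1(C)C
A3 | alternative 2 | 7-hydroxy derivative of target 33 (cyclobutanol) | C/C=C(/C)C(=O)O[C@@H]1C[C@@H](OC(=O)/C(C)=C/C)[C@@]2(C)[C@@H]3C(=O)C=C(C)[C@H]2[C@]3(O)C1(C)C
A4 | alternative 3 | 1,3-dimethyltricyclo[4.1.0.0(2,7)]hept-3-en-5-one (bicyclobutane with the enone bridge) | CC1=CC(=O)[C@H]2[C@@]3(C)[C@@H]1[C@@H]23
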